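## Analysis of the target

Compound 17 is a flavonol. Benzo ring A and 4-pyranone ring C form a 4H-chromen-4-one, and ring B, a 4-methoxyphenyl group, sits on C2. There is no stereocentre, and the only alkene outside the rings ends in two methyl groups, so no configuration has to be set or preserved. The task is to tell the oxygens apart: O3 and O5 are free hydroxyls, O7 carries a 3-methylbut-2-enyl (prenyl) group and O4' a methyl group.

The prenyl aryl ether is the delicate part. Acid cleaves or cyclises it, catalytic hydrogenation saturates or cleaves it, an electrophilic oxidant attacks its trisubstituted alkene first, and strong heating starts a Claisen rearrangement. The 3-hydroxy-4-pyranone is an enol that air oxidises in strong base, whereas the C5 hydroxyl is hydrogen-bonded to the C4 carbonyl and barely reacts under mild alkylation. Ring A is a 2,4,6-trioxygenated aryl ketone with C4a squeezed between C5–O and C8a–O1, which makes a stepwise build-up by acylation and later ring closure long.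

The plan rests on three facts. The two bonds from ring A into ring C, C8a–O1 and C4a–C4, start from neighbouring carbons. The acyl-bearing C4a has the C5 oxygen as its other neighbour. The C7 oxygen lies two positions beyond C5. This is the pattern produced when a nucleophile–electrophile pair adds across a benzyne bearing alkoxy groups at its positions 3 and 5.

## Retrosynthetic reasoning

**O7–prenyl.** The first cut is the O7–CH2 bond of the prenyl ether, leading from 17 to the triol 15 (kaempferide) and prenyl bromide 16.
- It comes first in the backward direction because the allyl ether would not survive the rest of the endgame. Oxygen transfer to C2=C3 would hit the more electron-rich prenyl alkene, and hydrogenolysis would saturate or cleave it.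
- The gain is that all earlier steps may use oxidants and reductive deprotection.
- The forward reaction must pick O7 out of three hydroxyls. O5 is removed from competition by its chelate with C4=O, and O7 differs from O3 by its higher acidity.

**Benzyl ethers.** The hydroxyls at C5 and C7 of 15 are masked as benzyl ethers, giving 14.
- Benzyl tolerates an alkyllithium at low temperature, hot fluoride and a neutral oxidant.
- Both groups leave in one neutral operation that touches neither the C4' methyl ether nor the C3 enol.
- Two identical groups also keep the ring A building block symmetric, which removes a regiochemical question further back.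

**C3–O.** The C3–O bond of 14 is cut, by way of epoxide 13, to give flavone 12.
- The oxygen is introduced late because the C2–C3–C4 unit can then come from a plain alkynoic acid. An alkyne has no place for a C3 oxygen.
- The forward reaction must epoxidise the C2=C3 bond, which is an enol ether and a vinylogous ester at once, and then isomerise the epoxide to the enol.

**Ring C.** Ring C of 12 is cut at three bonds at once.
- Opening O1–C2 gives the ortho-hydroxyaryl ynone 11. Removing O1–C8a and C4–C4a from 11 leaves aryne 10 and 3-(4-methoxyphenyl)propiolic acid 9, whose carboxyl group supplies both O1 and C4.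
- The customary cuts first make the crowded aryl ketone and then spend further steps on C2–C3 and on ring closure. This cut places the oxygen and the acyl group on adjacent carbons in a single event, and ring closure follows in the same flask.
- The polarity fits. The carbon of 10 remote from the flanking benzyloxy group is electrophilic, and the carbon next to that group carries the charge after addition. The acyl group therefore ends up between O1 and the C5 oxygen.
- Aryne 10 is released from the ortho-silylaryl triflate 8.

**Aryne precursor.** Triflate 8 is traced back through its O–S bond to silylphenol 7, which is unmasked from carbamate 6.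
- The C–Si bond of 6 is cut to give carbamate 2, passing through 5, 4 and 3. Carbamate 2 comes from the purchasable 3,5-bis(benzyloxy)phenol 1.
- The carbamate both directs lithiation to the carbon between itself and a benzyloxy group and leaves again under mild base.
- Because 1 is symmetric, the two such carbons are identical and only one silylated product is possible from carbamate-directed lithiation.

## Alternatives that were turned down

**Alternative 1:** Ring A is the ring that is built.
- *Disconnection.* Cutting C4a–C5 and C8–C8a leads to two fragments. The first is a monocyclic pyranone that already holds ring B and the protected C3 oxygen, 3-(methoxymethoxy)-2-(4-methoxyphenyl)-5-(phenylsulfinyl)-4H-pyran-4-one A2. The second is the four-carbon unit 1-methoxy-1,3-bis(trimethylsilyloxy)buta-1,3-diene A3.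
- *Forward key step.* The CH2 terminus of A3 bonds to the pyranone carbon next to the ring oxygen (later C8a). The ketene acetal terminus bonds to the sulfinyl-bearing carbon (later C4a). Syn elimination of the sulfoxide and loss of the acetal methoxy group then aromatise the adduct to 5,7-dihydroxy-3-(methoxymethoxy)-2-(4-methoxyphenyl)-4H-chromen-4-one A1.
- *For.* In A1, O3 is masked and O5 is chelated, so 16 can only alkylate O7. This gives 5-hydroxy-3-(methoxymethoxy)-2-(4-methoxyphenyl)-7-(3-methylbut-2-enyloxy)-4H-chromen-4-one A4. No C3 oxidation and no hydrogenolysis are needed. On the last alkylation this plan is stronger than the chosen route, whose step 7 separates O7 from O3 by acidity alone.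
- *Against.* A2 cannot be bought. Making the pyranone ring, oxygenating C3, and sulfenylating and oxidising C5 is a synthesis of its own, so the difficulty of ring C is moved rather than solved. A 4-pyranone is a vinylogous ester with some aromatic character and a reluctant dienophile. A3 hydrolyses easily and tends to stop after the first, Michael-type bond. The final step is an acidic acetal cleavage on A4 in the presence of the acid-labile prenyl ether.
- *Comparison.* The chosen strategy offers purchasable carbon fragments and a ring-forming step that makes three bonds from them. Its weak point is a final alkylation that has a simple protecting-group remedy.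

**Alternative 2:** Ring C is cut at C3–C4 and O1–C8a.
- *Disconnection.* C2, C3, ring B and the protected O3 come from 2-(methoxymethoxy)-1-(4-methoxyphenyl)ethan-1-one A6. Ring A together with C4 comes from 2,4,6-trifluorobenzoyl chloride A7.
- *Forward key step.* A lithium amide base forms the enolate of A6, and C-acylation by A7 gives a 1,3-diketone. The diketone enolate oxygen displaces an ortho fluoride by addition–elimination, closing ring C to 5,7-difluoro-3-(methoxymethoxy)-2-(4-methoxyphenyl)-4H-chromen-4-one A5.
- *For.* Both partners are cheap, the two ortho fluorides are equivalent, the C3 oxygen is in place from the start, and the chromenone is reached in one flask. It gets to the bicycle in fewer steps than the chosen route, which needs three steps for its aryne precursor.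
- *Against.* The C5 and C7 oxygens are still missing, and two C–F bonds must be exchanged in turn for two different oxygen groups. Both are activated by the same C4 carbonyl (C7 para, C5 ortho), so the site of the first substitution by the alkoxide of 3-methylbut-2-en-1-ol A8 depends on a small difference. Metal chelation to the carbonyl can turn that difference towards C5. The first alkoxy donor then deactivates the ring, so the second exchange needs a hydroxide surrogate and forcing base. Under such conditions hard nucleophiles add to C2 and open ring C. O-acylation of the enolate competes in the key step, and the route also ends with acid treatment of A4.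
- *Comparison.* The chosen strategy carries the ring A oxygens through the ring-forming step at their final positions, so no oxygen has to be placed on ring A afterwards.

**Alternative 3:** Ring C is cut at C4a–C4, C4–C3 and O1–C2.
- *Disconnection.* C4 comes from carbon monoxide A12, ring A from 2-iodobenzene-1,3,5-triyl triacetate A10, and C2, C3 and ring B from 1-ethynyl-4-methoxybenzene A11.
- *Forward key step.* The C–I bond adds oxidatively to zerovalent palladium, A12 inserts, and the acyl complex is alkynylated by A11. The secondary amine solvent removes the acetates and adds reversibly to the ynone. The ortho phenol then closes to 5,7-dihydroxy-2-(4-methoxyphenyl)-4H-chromen-4-one (acacetin) A9.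
- *For.* It forms one ring and three bonds like the chosen key step, is catalytic, uses commodity partners, and the amine-assisted closure is reliably 6-endo. A10 is about two steps from a bulk phenol. In atom economy and precursor length it is at least as good as the aryne route, which consumes a silyl group, a triflate and excess CsF.
- *Against.* The C–I bond lies between two acyloxy groups on a very electron-rich ring. Oxidative addition and insertion of A12 are therefore slow, and direct alkynylation followed by closure to a five-membered furan ring can take over. The amine strips the acetates early, leaving an iodinated triphenol that loses iodine through its keto tautomer and binds the metal. A9 arrives unprotected and cannot go into the C3 oxidation as it stands. Its O5 and O7 would have to be protected again, in effect making 12, so the apparent saving is spent. A toxic gas must also be handled.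
- *Comparison.* The chosen strategy delivers 12 directly in the protected form that the C3 oxidation needs, and its regiochemistry is fixed by the substrate rather than by a competition between catalytic pathways.

Key step: step 4

Remark: compounds 1, 9 and 16 are taken as purchasable. Epoxide 13 forms as a racemate, its SMILES shows one enantiomer of the necessarily cis-fused ring, and both stereocentres vanish again within step 5.

## Route

Step 1
Reactants: 1 3,5-bis(benzyloxy)phenol
Product: 2 3,5-bis(benzyloxy)phenyl isopropylcarbamate
Conditions: i-PrNCO (1.5 equiv), Et3N (0.2 equiv), CH2Cl2, rt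
Reagents that add atoms: isopropyl isocyanate, CC(C)N=C=O
Why: Base-catalysed addition of a phenol to an isocyanate, and 1 has only one nucleophilic site. The secondary carbamate is chosen because, once N-silylated, it directs lithiation strongly, and it can later be removed by a mild E1cB cleavage that an N,N-dialkyl carbamate does not allow.

Step 2
Reactants: 2 3,5-bis(benzyloxy)phenyl isopropylcarbamate
Product: 6 3,5-bis(benzyloxy)-2-(trimethylsilyl)phenyl isopropylcarbamate, via N-silyl carbamate 3 (not isolated), via aryllithium 4 (not isolated), via doubly silylated carbamate 5 (not isolated)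
Conditions: TBSOTf (1.1 equiv), TMEDA (1.1 equiv), Et2O, 0 °C to rt; TMEDA (2 equiv), n-BuLi (2 equiv), −78 °C; TMSCl (3.5 equiv), −78 °C to rt; aq. NaHSO4 work-up
Reagents that add atoms: chlorotrimethylsilane, C[Si](C)(C)Cl; for the intermediates only: tert-butyldimethylsilyl trifluoromethanesulfonate, CC(C)(C)[Si](C)(C)OS(=O)(=O)C(F)(F)F (silyl group on nitrogen in 3, 4 and 5) and n-butyllithium, [Li]CCCC (lithium of 4)
Why: Directed ortho-metalation of an O-aryl carbamate with temporary N-silylation of the N–H. The carbamate carbonyl delivers the base to C2 (C6 is identical by symmetry), which the adjacent benzyloxy group acidifies further, whereas C4 lies between two weaker directors. At −78 °C aryllithium 4 should neither undergo the anionic Fries shift nor be overtaken by benzylic deprotonation, and the N–Si bond of 5 is hydrolysed in the acidic work-up.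

Step 3
Reactants: 6 3,5-bis(benzyloxy)-2-(trimethylsilyl)phenyl isopropylcarbamate
Product: 8 3,5-bis(benzyloxy)-2-(trimethylsilyl)phenyl trifluoromethanesulfonate, via silylphenol 7 (not isolated)
Conditions: Et2NH (1.2 equiv), DBU (1.5 equiv), MeCN, 40 °C; then PhNTf2 (1.5 equiv), MeCN, rt
Reagents that add atoms: N-phenylbis(trifluoromethanesulfonimide), O=S(=O)(N(c1ccccc1)S(=O)(=O)C(F)(F)F)C(F)(F)F
Why: DBU removes the N–H proton and the carbamate breaks down by E1cB to the phenoxide of 7 and an isocyanate, which Et2NH traps as a urea. The phenoxide is then sulfonylated in the same flask by the mild triflyl donor. No acid or fluoride is present, so the C–Si bond should be kept, although it is prone to protodesilylation on this electron-rich ring.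

Step 4
Reactants: 8 3,5-bis(benzyloxy)-2-(trimethylsilyl)phenyl trifluoromethanesulfonate; 9 3-(4-methoxyphenyl)propiolic acid
Product: 12 5,7-bis(benzyloxy)-2-(4-methoxyphenyl)-4H-chromen-4-one, via aryne 10 (not isolated), via hydroxyaryl ynone 11 (not isolated)
Conditions: 8 (1.5 equiv), 9 (1 equiv), CsF (4 equiv), THF (ca. 0.02 M), sealed tube, 125 °C
Reagents that add atoms: none
Why: Fluoride attacks the silicon of 8, triflate leaves, and aryne 10 is released gradually. The benzyloxy group beside the triple bond distorts and polarises it, so the caesium carboxylate of 9 adds through oxygen at the far carbon (O1–C8a) and the charge develops on the carbon ortho to that benzyloxy group, where induction stabilises it. This aryl anion lies next to the new aryl ester, and because the rigid alkyne holds its β-carbon out of reach the anion can only attack the carbonyl, passing through a four-membered alkoxide that opens to the ortho-acyl phenoxide, the salt of 11 (C4–C4a). The phenoxide then adds to the β-carbon of the ynone in a 6-endo-dig oxa-Michael closure (O1–C2, ring C), and the allenolate takes up the proton that 9 brought in. The closest known reaction type is the fluoride-induced insertion of arynes into the C–O bond of carboxylic acids to give ortho-hydroxyaryl ketones, which with arylpropiolic acids runs on to flavones, and only the substitution of the aryne differs here. No stereocentre is formed. Three selectivities are needed: the site of attack on 10, secured by the flanking benzyloxy group (the second one, para to the anionic carbon, has little influence); acyl transfer ahead of protonation, helped by dilution, heat and excess CsF that binds the acidic proton as bifluoride; and 6-endo over 5-exo closure, helped by conjugate polarisation of the ynone and by reversibility under the hot basic conditions, which lets the more stable pyranone accumulate.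

Step 5
Reactants: 12 5,7-bis(benzyloxy)-2-(4-methoxyphenyl)-4H-chromen-4-one
Product: 14 5,7-bis(benzyloxy)-3-hydroxy-2-(4-methoxyphenyl)-4H-chromen-4-one, via flavone epoxide 13 (not isolated)
Conditions: dimethyldioxirane (ca. 0.08 M in acetone, 3–5 equiv), CH2Cl2, 0 °C to rt; evaporate; p-TsOH·H2O (cat.), CH2Cl2, rt
Reagents that add atoms: dimethyldioxirane, CC1(C)OO1
Why: Neutral electrophilic epoxidation of the C2=C3 bond, which O1 and the anisyl group keep electron-rich enough, followed by acid-induced isomerisation, a known way from flavones to flavonols. The epoxide opens at C2 because the cation there is stabilised by O1 and the 4-methoxyphenyl ring, and loss of H3 restores the pyranone. The two stereocentres of 13 are cis by ring constraint, racemic, and destroyed in the same step.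

Step 6
Reactants: 14 5,7-bis(benzyloxy)-3-hydroxy-2-(4-methoxyphenyl)-4H-chromen-4-one
Product: 15 3,5,7-trihydroxy-2-(4-methoxyphenyl)-4H-chromen-4-one (kaempferide)
Conditions: H2 (1 atm), 10% Pd/C, THF–MeOH, rt
Reagents that add atoms: none
Why: Catalytic hydrogenolysis of two aryl benzyl ethers. The tetrasubstituted C2=C3 bond of the pyranone, the C4 carbonyl and the aryl methyl ether are inert under these mild conditions.

Step 7
Reactants: 15 3,5,7-trihydroxy-2-(4-methoxyphenyl)-4H-chromen-4-one (kaempferide); 16 prenyl bromide (1-bromo-3-methylbut-2-ene)
Product: 17 3,5-dihydroxy-2-(4-methoxyphenyl)-7-[(3-methylbut-2-en-1-yl)oxy]-4H-chromen-4-one (target)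
Conditions: K2CO3 (1.0 equiv), 16 (1.05 equiv), DMF, 0 °C to rt
Reagents that add atoms: none
Why: Williamson ether synthesis by SN2 at the primary carbon of 16. O7–H, para to the C4 carbonyl, is a vinylogous carboxylic acid and clearly the most acidic site, O5–H is locked in a six-membered chelate, and O3–H is a weaker acid that is also hydrogen-bonded. With one equivalent of base essentially only the 7-phenoxide is present, and because nucleophilicity rises less steeply than basicity, the trace of 3-oxide cannot make up for its low concentration.

## Compound list

1 | 3,5-bis(benzyloxy)phenol | Oc1cc(OCc2ccccc2)cc(OCc2ccccc2)c1 | starting material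
2 | 3,5-bis(benzyloxy)phenyl isopropylcarbamate | CC(C)NC(=O)Oc1cc(OCc2ccccc2)cc(OCc2ccccc2)c1 | intermediate
3 | 3,5-bis(benzyloxy)phenyl N-(tert-butyldimethylsilyl)-N-isopropylcarbamate | CC(C)N(C(=O)Oc1cc(OCc2ccccc2)cc(OCc2ccccc2)c1)[Si](C)(C)C(C)(C)C | intermediate
4 | [2,4-bis(benzyloxy)-6-{[(tert-butyldimethylsilyl)(isopropyl)carbamoyl]oxy}phenyl]lithium | [Li]c1c(OC(=O)N(C(C)C)[Si](C)(C)C(C)(C)C)cc(OCc2ccccc2)cc1OCc1ccccc1 | intermediate
5 | 3,5-bis(benzyloxy)-2-(trimethylsilyl)phenyl N-(tert-butyldimethylsilyl)-N-isopropylcarbamate | CC(C)N(C(=O)Oc1cc(OCc2ccccc2)cc(OCc2ccccc2)c1[Si](C)(C)C)[Si](C)(C)C(C)(C)C | intermediate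
6 | 3,5-bis(benzyloxy)-2-(trimethylsilyl)phenyl isopropylcarbamate | CC(C)NC(=O)Oc1cc(OCc2ccccc2)cc(OCc2ccccc2)c1[Si](C)(C)C | intermediate
7 | 3,5-bis(benzyloxy)-2-(trimethylsilyl)phenol | C[Si](C)(C)c1c(O)cc(OCc2ccccc2)cc1OCc1ccccc1 | intermediate
8 | 3,5-bis(benzyloxy)-2-(trimethylsilyl)phenyl trifluoromethanesulfonate | C[Si](C)(C)c1c(OCc2ccccc2)cc(OCc2ccccc2)cc1OS(=O)(=O)C(F)(F)F | intermediate
9 | 3-(4-methoxyphenyl)propiolic acid | COc1ccc(C#CC(=O)O)cc1 | starting material
10 | 3,5-bis(benzyloxy)benzyne (3,5-bis(benzyloxy)-1,2-didehydrobenzene) | C1#CC(OCc2ccccc2)=CC(OCc2ccccc2)=C1 | intermediate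
11 | 1-[2,4-bis(benzyloxy)-6-hydroxyphenyl]-3-(4-methoxyphenyl)prop-2-yn-1-one (present as its caesium phenoxide) | COc1ccc(C#CC(=O)c2c(O)cc(OCc3ccccc3)cc2OCc2ccccc2)cc1 | intermediate
12 | 5,7-bis(benzyloxy)-2-(4-methoxyphenyl)-4H-chromen-4-one | COc1ccc(-c2cc(=O)c3c(OCc4ccccc4)cc(OCc4ccccc4)cc3o2)cc1 | intermediate
13 | rac-4,6-bis(benzyloxy)-1a-(4-methoxyphenyl)-1a,7a-dihydro-7H-oxireno[2,3-b]chromen-7-one (cis-fused 2,3-epoxide of 12, one enantiomer drawn) | COc1ccc([C@]23O[C@H]2C(=O)c2c(OCc4ccccc4)cc(OCc4ccccc4)cc2O3)cc1 | intermediate
14 | 5,7-bis(benzyloxy)-3-hydroxy-2-(4-methoxyphenyl)-4H-chromen-4-one | COc1ccc(-c2oc3cc(OCc4ccccc4)cc(OCc4ccccc4)c3c(=O)c2O)cc1 | intermediate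
15 | 3,5,7-trihydroxy-2-(4-methoxyphenyl)-4H-chromen-4-one (kaempferide) | COc1ccc(-c2oc3cc(O)cc(O)c3c(=O)c2O)cc1 | intermediate
16 | prenyl bromide (1-bromo-3-methylbut-2-ene) | CC(C)=CCBr | starting material
17 | 3,5-dihydroxy-2-(4-methoxyphenyl)-7-[(3-methylbut-2-en-1-yl)oxy]-4H-chromen-4-one | COc1ccc(-c2oc3cc(OCC=C(C)C)cc(O)c3c(=O)c2O)cc1 | target

## Step count and least certain steps

Total step count: 7. Longest linear sequence: 7 steps (1 to 17). Compounds 9 and 16 enter as purchased.

**Step 4 (key step).**
- *Risk.* The most likely failure is protonation of the aryl anion before the acyl shift, which amounts to plain O-arylation of the acid. It is a real danger here because the flanking benzyloxy group stabilises the anion and the acyl group must enter a site with two ortho substituents. Thermal decarboxylation of the propiolate and 5-exo closure of the phenoxide onto the ynone are further losses.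
- *Fallback.* It sets out from 2 and 9 and returns at 12. C4–C4a is made by polar acylation, and O1–C8a is kept from the phenol.
- Acid 9 is activated with 1,1'-carbonyldiimidazole and treated with N,O-dimethylhydroxylamine hydrochloride to give the Weinreb amide N-methoxy-3-(4-methoxyphenyl)-N-methylprop-2-ynamide F1.
- Carbamate 2 is N-silylated and lithiated as in step 2, and aryllithium 4 is quenched with F1 in place of the chlorosilane. The chelated tetrahedral adduct holds until a dilute aqueous HCl work-up, which also removes the N-silyl group. This should give 3,5-bis(benzyloxy)-2-[3-(4-methoxyphenyl)prop-2-ynoyl]phenyl isopropylcarbamate F2.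
- Et2NH and DBU in MeCN then cleave the carbamate as in step 3. The freed phenoxide of 11 closes to 12, and reversible conjugate addition of the amine to the ynone steers the closure into the 6-endo mode.

**Step 7.**
- *Risk.* Alkylation may spill over to O3, either as a second alkylation or in place of the first, if more than the monoanion is present. C-prenylation at C6 or C8 of the phloroglucinol-type phenoxide is also possible.
- *Fallback.* It sets out from 14 and returns at 17. Selectivity by acidity is replaced by protection of O3.
- Compound 14 is acetylated (Ac2O, pyridine) to 5,7-bis(benzyloxy)-2-(4-methoxyphenyl)-4-oxo-4H-chromen-3-yl acetate F3.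
- Hydrogenolysis as in step 6 gives 5,7-dihydroxy-2-(4-methoxyphenyl)-4-oxo-4H-chromen-3-yl acetate F4, in which O7 is the only free, non-chelated hydroxyl.
- Alkylation with 16 and K2CO3 in dry acetone gives 5-hydroxy-2-(4-methoxyphenyl)-7-[(3-methylbut-2-en-1-yl)oxy]-4-oxo-4H-chromen-3-yl acetate F5.
- Brief methanolysis (K2CO3, MeOH, 0 °C) removes the acetate and gives 17. The price is two more steps.

**Step 2.**
- *Risk.* The alkyllithium–diamine base may remove a benzylic proton of a benzyl ether, followed by Wittig rearrangement. It may also lithiate C4 between the two benzyloxy groups. Warming before the quench would trigger the anionic Fries shift.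
- *Fallback.* It sets out from 1, returns at 8, and replaces steps 1 to 3 by halogen–metal exchange, which outruns any deprotonation.
- Ortho-selective bromination of 1 (NBS, catalytic i-Pr2NH, CH2Cl2, low temperature) gives 3,5-bis(benzyloxy)-2-bromophenol F6, which may need separation from its para isomer.
- Hexamethyldisilazane converts F6 into [3,5-bis(benzyloxy)-2-bromophenoxy]trimethylsilane F7.
- n-BuLi in THF at −78 °C exchanges the bromine, and the silyl group migrates from oxygen to carbon (retro-Brook rearrangement) to give the lithium salt of 7. Tf2O added to the same flask gives 8.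

**Step 5.**
- *Risk.* The C2=C3 bond is conjugated to the carbonyl and may be epoxidised slowly. The excess oxidant then has time to oxidise benzylic C–H bonds or the electron-rich ring A. The epoxide may also open with migration instead of proton loss.
- *Fallback.* It sets out from 12, returns at 14, and replaces electrophilic oxygen transfer by deprotonation.
- Lithium diisopropylamide in THF at −78 °C removes H3, the most acidic C–H of the flavone.
- B(OMe)3 traps the anion as dimethyl [5,7-bis(benzyloxy)-2-(4-methoxyphenyl)-4-oxo-4H-chromen-3-yl]boronate F8.
- H2O2 in AcOH oxidises the C–B bond to the C3 hydroxyl of 14.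

## Further compounds

F1 | step 4 | N-methoxy-3-(4-methoxyphenyl)-N-methylprop-2-ynamide | COc1ccc(C#CC(=O)N(C)OC)cc1
F2 | step 4 | 3,5-bis(benzyloxy)-2-[3-(4-methoxyphenyl)prop-2-ynoyl]phenyl isopropylcarbamate | COc1ccc(C#CC(=O)c2c(OC(=O)NC(C)C)cc(OCc3ccccc3)cc2OCc2ccccc2)cc1
F3 | step 7 | 5,7-bis(benzyloxy)-2-(4-methoxyphenyl)-4-oxo-4H-chromen-3-yl acetate | COc1ccc(-c2oc3cc(OCc4ccccc4)cc(OCc4ccccc4)c3c(=O)c2OC(C)=O)cc1
F4 | step 7 | 5,7-dihydroxy-2-(4-methoxyphenyl)-4-oxo-4H-chromen-3-yl acetate | COc1ccc(-c2oc3cc(O)cc(O)c3c(=O)c2OC(C)=O)cc1
F5 | step 7 | 5-hydroxy-2-(4-methoxyphenyl)-7-[(3-methylbut-2-en-1-yl)oxy]-4-oxo-4H-chromen-3-yl acetate | COc1ccc(-c2oc3cc(OCC=C(C)C)cc(O)c3c(=O)c2OC(C)=O)cc1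
F6 | step 2 | 3,5-bis(benzyloxy)-2-bromophenol | Oc1cc(OCc2ccccc2)cc(OCc2ccccc2)c1Br
F7 | step 2 | [3,5-bis(benzyloxy)-2-bromophenoxy]trimethylsilane | C[Si](C)(C)Oc1cc(OCc2ccccc2)cc(OCc2ccccc2)c1Br
F8 | step 5 | dimethyl [5,7-bis(benzyloxy)-2-(4-methoxyphenyl)-4-oxo-4H-chromen-3-yl]boronate | COB(OC)c1c(-c2ccc(OC)cc2)oc2cc(OCc3ccccc3)cc(OCc3ccccc3)c2c1=O
A1 | alternative 1 | 5,7-dihydroxy-3-(methoxymethoxy)-2-(4-methoxyphenyl)-4H-chromen-4-one | COCOc1c(-c2ccc(OC)cc2)oc2cc(O)cc(O)c2c1=O
A2 | alternative 1 | 3-(methoxymethoxy)-2-(4-methoxyphenyl)-5-(phenylsulfinyl)-4H-pyran-4-one | COCOc1c(-c2ccc(OC)cc2)occ(S(=O)c2ccccc2)c1=O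
A3 | alternative 1 | 1-methoxy-1,3-bis(trimethylsilyloxy)buta-1,3-diene | COC(O[Si](C)(C)C)=CC(=C)O[Si](C)(C)C
A4 | alternative 1 | 5-hydroxy-3-(methoxymethoxy)-2-(4-methoxyphenyl)-7-(3-methylbut-2-enyloxy)-4H-chromen-4-one | COCOc1c(-c2ccc(OC)cc2)oc2cc(OCC=C(C)C)cc(O)c2c1=O
A5 | alternative 2 | 5,7-difluoro-3-(methoxymethoxy)-2-(4-methoxyphenyl)-4H-chromen-4-one | COCOc1c(-c2ccc(OC)cc2)oc2cc(F)cc(F)c2c1=O
A6 | alternative 2 | 2-(methoxymethoxy)-1-(4-methoxyphenyl)ethan-1-one | COCOCC(=O)c1ccc(OC)cc1
A7 | alternative 2 | 2,4,6-trifluorobenzoyl chloride | O=C(Cl)c1c(F)cc(F)cc1F
A8 | alternative 2 | 3-methylbut-2-en-1-ol | CC(C)=CCO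
A9 | alternative 3 | 5,7-dihydroxy-2-(4-methoxyphenyl)-4H-chromen-4-one (acacetin) | COc1ccc(-c2cc(=O)c3c(O)cc(O)cc3o2)cc1
A10 | alternative 3 | 2-iodobenzene-1,3,5-triyl triacetate | CC(=O)Oc1cc(OC(C)=O)c(I)c(OC(C)=O)c1
A11 | alternative 3 | 1-ethynyl-4-methoxybenzene | C#Cc1ccc(OC)cc1
A12 | alternative 3 | carbon monoxide | [C-]#[O+]
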